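At early times both runs lost starting material at a pace that looked first-order, and the question was what stood in a third flask at its end.

| setting | epsilon | alpha | flask |
|---|---|---|---|
| starting material | 0.0010 M | 0.0015 M | 0.0020 M |
| partner | 1.5 equiv | 1.5 equiv | 1.50 equiv |
| initiator | 2.5 mol% | 2.5 mol% | 2.5 mol% |
| remark | run made earlier | run made earlier |  |
| time |  |  | 3.0 min |

| run | time / min | product / % | starting material / % |
|---|---|---|---|
| epsilon | 0.167 | 6.0 | 94.1 |
| epsilon | 0.500 | 15.9 | 86.7 |
| epsilon | 0.833 | 25.9 | 74.0 |
| epsilon | 1.33 | 36.7 | 62.0 |
| epsilon | 2.00 | 55.7 | 46.2 |
| epsilon | 2.50 | 63.0 | 36.3 |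
| alpha | 0.200 | 8.5 | 90.6 |
| alpha | 0.333 | 12.5 | 84.7 |
| alpha | 0.500 | 19.7 | 80.2 |
| alpha | 0.833 | 30.3 | 68.8 |
| alpha | 1.33 | 46.7 | 54.1 |
| alpha | 2.50 | 73.0 | 25.6 |

(each reading ± 1 percentage point)

- a species is counted by the starting material in it: one ended chains A counts as two
- amounts and yields of by-product count crystals too
- given per volume of solution although it is solid: crystals
- the analysis behind the earlier runs scatters by 1 percentage point, standard deviation
- reactions considered so far: initiator -> 2 initiating radical; partner + first chain carrier -> product + second chain carrier; starting material + second chain carrier -> by-product + first chain carrier; crystals <-> by-product; 2 second chain carrier -> ended chains B; starting material + initiating radical -> capped initiator + first chain carrier; 2 first chain carrier -> ended chains A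

- product present at 3.0 min, in percent of the starting material charged
- starting material present at 3.0 min, in percent of the starting material charged

But the first-order constant of the alpha run rose from 0.449 min⁻¹ at 0.833 min to 0.545 min⁻¹ at 2.50 min, so I followed one partner molecule instead. Each turn of the chain spends one partner and one starting material, so the starting material read gives an estimate of the fraction of partner left. If a partner molecule runs the same risk at each moment, that fraction falls pseudo-first-order. Its pace as read in the alpha run was 0.280 min⁻¹ at 0.833 min and 0.274 min⁻¹ at 2.50 min, so one number was enough for these two readings. The alpha pace stood 1.24 times the epsilon pace, near the square root of the concentration ratio, 1.22. Scaling by that root, I reckoned for the flask the depletion number, the logarithm of partner charged over partner left, as 0.949. That leaves 38.7% of the partner, hence 8.05% starting material and 92.0% product.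

The forecast, which differs from my reckoning, gave 83% product and 16% starting material, scaling a first-order constant, and remarked “Partner-limited kinetics would fit this too”.

The flask gave 89.8% product and 10.0% starting material.

    initiator → 2 initiating radical (k = 2.50 × 10⁻⁴ s⁻¹)
    partner + first chain carrier → product + second chain carrier (k = 7.90 × 10⁵ M⁻¹ s⁻¹)
    starting material + second chain carrier → by-product + first chain carrier (k = 1.90 × 10⁶ M⁻¹ s⁻¹)
    crystals ⇌ by-product, rate k4*(cs4 - [by-product]) while solid is left; crystals form when [by-product] > cs4 (solubility = 0.0310 mM, k = 0.150 s⁻¹)
    2 second chain carrier → ended chains B (k = 2.00 × 10⁷ M⁻¹ s⁻¹)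
    starting material + initiating radical → capped initiator + first chain carrier (k = 2.20 × 10⁸ M⁻¹ s⁻¹)
    2 first chain carrier → ended chains A (k = 2.70 × 10⁸ M⁻¹ s⁻¹)

The flask kept 40% of its partner, a depletion number of 0.916 against my 0.949. A neighbouring flask with 0.0080 M of starting material, the same equivalents and loading, and the same time scales to 1.90, more than the 1.10 at which the reckoning has the starting material, the limiting reagent, used up, so the reckoning stops the partner at 33.3% of its charge. At 3.00 min that neighbouring flask held 0% starting material, 99.9% product and 33.4% of its partner.

(Readings and results come from a simulation from invented constants, noise included.)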